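**Plan**

1. Cuts: ring B (the benzo ring of the dihydrobenzofuran) is opened at C7–C6, C5–C4 and C4–C3a by a carbene benzannulation, which brings in a surplus C4 hydroxyl that is removed afterwards. Further cuts are the lactone Cα–CH2 bond to ring C, the C1–C2 bond of the 1,2-diarylpropane-1,3-diol and the C2–C3 bond of the dihydrofuran (two aldols).
2. Feature used: ring B is a pentasubstituted benzene whose C7a–C3a edge is the enol ether double bond of a 2,3-dihydrofuran, with OMe on C7 and the lactone CH2 on C5. C7 can therefore come from a methoxycarbene carbon, C6 and C5 from a terminal alkyne, and C4 from one CO ligand.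
3. Forward order: (a) a trans γ-aryl lactone is turned into a 5-stannyl-2,3-dihydrofuran and then into chromium methoxycarbene 15; (b) the (R)-β-propargyl butyrolactone 21 is made; (c) the ring C–D benzylic bromide 36 is made. Lactone 21 is benzylated with 36 to give alkyne 37; 15 and 37 then close ring B last. Triflate/formate deoxygenation and desilylation finish the synthesis.
4. Stereochemistry: one auxiliary, (4S)-4-benzyl-1,3-oxazolidin-2-one, sets C2/C3 of the dihydrofuran (syn aldol, lactonisation to the trans lactone), the lactone β-carbon (enolate alkylation) and the diol pair (magnesium-catalysed anti aldol). The lactone α-carbon follows from trans alkylation under substrate control.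

Key step: step 23

Assumption: the magnesium-catalysed aldol of the arylacetyl imide 30 is taken to follow the facial sense established for N-propionyl imides (chelated enolate, attack anti to the benzyl group, anti adduct).

Abbreviations: TBS = tert-butyldimethylsilyl; Ar = 4-(TBS-oxy)-3-methoxyphenyl. Ring A is the aryl ring on C2 of the dihydrobenzofuran, ring B its benzo ring, ring C the central phenol ring, ring D the aryl ring on the carbinol carbon.

**Carbene branch**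

Step 1
Reactants: 1 vanillin
Product: 2 4-(TBS-oxy)-3-methoxybenzaldehyde
Conditions: TBSCl, imidazole, DMF, rt
Reagents that add atoms: tert-butyldimethylsilyl chloride, CC(C)(C)[Si](C)(C)Cl
Why: Routine silyl protection of the phenol keeps the acidic OH out of the boron and magnesium aldol reactions in which 2 is used twice.

Step 2
Reactants: 3 (4S)-4-benzyl-1,3-oxazolidin-2-one; 4 methyl 4-chloro-4-oxobutanoate
Product: 5 methyl 4-[(4S)-4-benzyl-2-oxo-1,3-oxazolidin-3-yl]-4-oxobutanoate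
Conditions: n-BuLi, THF, −78 °C; then 4, −78 to 0 °C
Reagents that add atoms: none
Why: N-acylation of the lithiated oxazolidinone by the acid chloride is far faster than attack at the methyl ester, so the succinate is attached to the auxiliary at one end only.

Step 3
Reactants: 5 methyl 4-[(4S)-4-benzyl-2-oxo-1,3-oxazolidin-3-yl]-4-oxobutanoate; 2 4-(TBS-oxy)-3-methoxybenzaldehyde
Product: 7 (4S)-4-benzyl-3-[(2S,3S)-2-Ar-5-oxooxolane-3-carbonyl]-1,3-oxazolidin-2-one, via syn aldol adduct 6 (not isolated)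
Conditions: Bu2BOTf, i-Pr2NEt, CH2Cl2, 0 °C; 2, −78 to 0 °C; H2O2, pH 7 buffer, MeOH, 0 °C; PPTS (cat.), CH2Cl2 if lactonisation is incomplete
Reagents that add atoms: none
Why: Evans syn aldol in which the Z boron enolate formed on the imide side adds to 2 through a chair Zimmerman–Traxler transition state on the face away from the benzyl group, setting both centres of 6 as 3S,4S, after which the aldolate oxygen closes onto the methyl ester so that the syn pair is delivered as the trans 4,5-disubstituted γ-lactone.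

Step 4
Reactants: 7 (4S)-4-benzyl-3-[(2S,3S)-2-Ar-5-oxooxolane-3-carbonyl]-1,3-oxazolidin-2-one
Product: 8 (4R,5S)-5-Ar-4-(hydroxymethyl)oxolan-2-one
Conditions: NaBH4, THF/H2O, 0 °C
Reagents that add atoms: none
Why: Chemoselective borohydride reduction of the activated N-acyl oxazolidinone (reductive auxiliary cleavage) should give the primary alcohol and return 3 while the less electrophilic γ-lactone survives, the short cold contact limiting acyl migration to the new hydroxyl, and no stereocentre is touched.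

Step 5
Reactants: 8 (4R,5S)-5-Ar-4-(hydroxymethyl)oxolan-2-one
Product: 9 (4R,5S)-5-Ar-4-(TBS-oxymethyl)oxolan-2-one
Conditions: TBSCl, imidazole, CH2Cl2, 0 °C to rt
Reagents that add atoms: tert-butyldimethylsilyl chloride, CC(C)(C)[Si](C)(C)Cl
Why: Standard silylation of the primary alcohol, which also removes the hydroxyl that could translactonise.

Step 6
Reactants: 9 (4R,5S)-5-Ar-4-(TBS-oxymethyl)oxolan-2-one
Product: 11 [(2S,3R)-2-Ar-3-(TBS-oxymethyl)-2,3-dihydrofuran-5-yl]trimethylstannane, via ketene acetal triflate 10 (not isolated)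
Conditions: KN(SiMe3)2, PhNTf2, THF/DMPU, −78 °C; then Me3SnSnMe3, Pd(PPh3)4, LiCl, THF, −78 °C to rt
Reagents that add atoms: hexamethylditin, C[Sn](C)(C)[Sn](C)(C)C; N-phenylbis(trifluoromethanesulfonimide), O=S(=O)(N(c1ccccc1)S(=O)(=O)C(F)(F)F)C(F)(F)F (its CF3SO2 group is carried only by 10)
Why: O-sulfonylation of the potassium lactone enolate gives the cyclic ketene acetal triflate, whose C–O bond adds oxidatively to zerovalent palladium and is stannylated by hexamethylditin (Stille-type coupling), fixing the metal at C5 without touching the C2 and C3 centres because the only enolisable position is the ring CH2.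

Step 7
Reactants: 11 [(2S,3R)-2-Ar-3-(TBS-oxymethyl)-2,3-dihydrofuran-5-yl]trimethylstannane; 12 hexacarbonylchromium, Cr(CO)6
Product: 15 pentacarbonyl{methoxy[(2S,3R)-2-Ar-3-(TBS-oxymethyl)-2,3-dihydrofuran-5-yl]methylidene}chromium, via 5-lithio-2,3-dihydrofuran 13 (not isolated), via lithium acylpentacarbonylchromate 14 (not isolated)
Conditions: MeLi, THF, −78 °C; Cr(CO)6, THF, −78 °C to rt; then MeOTf, CH2Cl2, 0 °C
Reagents that add atoms: methyl triflate, COS(=O)(=O)C(F)(F)F; methyllithium, [Li]C (its lithium is carried only by 13 and 14)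
Why: Tin–lithium exchange gives the C5 vinyllithium regiospecifically, which adds to a CO ligand of Cr(CO)6 to give the acylchromate, and O-methylation with the hard electrophile MeOTf completes the classical Fischer carbene synthesis with the stereocentres untouched.

**Alkyne lactone**

Step 8
Reactants: 3 (4S)-4-benzyl-1,3-oxazolidin-2-one; 16 pent-4-ynoyl chloride
Product: 17 (4S)-4-benzyl-3-(pent-4-ynoyl)-1,3-oxazolidin-2-one
Conditions: n-BuLi, THF, −78 °C; then 16, −78 to 0 °C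
Reagents that add atoms: none
Why: N-acylation of the lithiated auxiliary with the acid chloride, the oxazolidinone anion being too weakly basic to disturb the terminal alkyne.

Step 9
Reactants: 17 (4S)-4-benzyl-3-(pent-4-ynoyl)-1,3-oxazolidin-2-one; 18 tert-butyl bromoacetate
Product: 19 tert-butyl (3R)-3-[(4S)-4-benzyl-2-oxo-1,3-oxazolidine-3-carbonyl]hex-5-ynoate
Conditions: NaN(SiMe3)2, THF, −78 °C; then 18, −78 to −40 °C
Reagents that add atoms: none
Why: Evans asymmetric alkylation in which the chelated Z sodium enolate, formed selectively because the imide α-CH is far more acidic than the alkyne CH, is attacked by the bromoacetate on the face opposite the benzyl group to set the R centre that becomes the lactone β-carbon.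

Step 10
Reactants: 19 tert-butyl (3R)-3-[(4S)-4-benzyl-2-oxo-1,3-oxazolidine-3-carbonyl]hex-5-ynoate
Product: 20 tert-butyl (3R)-3-(hydroxymethyl)hex-5-ynoate
Conditions: NaBH4, THF/H2O, 0 °C to rt
Reagents that add atoms: none
Why: Borohydride reductive cleavage of the imide gives the primary alcohol with recovery of 3, the hindered tert-butyl ester and the alkyne being inert under these conditions.

Step 11
Reactants: 20 tert-butyl (3R)-3-(hydroxymethyl)hex-5-ynoate
Product: 21 (4R)-4-(prop-2-yn-1-yl)oxolan-2-one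
Conditions: CF3CO2H, CH2Cl2, 0 °C to rt
Reagents that add atoms: none
Why: Acid cleaves the tert-butyl ester and the resulting γ-hydroxy acid lactonises (acid-catalysed lactonisation), the stereocentre being remote from any ionising position.

**Ring C–D bromide**

Step 12
Reactants: 22 methyl vanillate (methyl 4-hydroxy-3-methoxybenzoate); 23 allyl bromide
Product: 24 methyl 3-methoxy-4-(prop-2-en-1-yloxy)benzoate
Conditions: K2CO3, acetone, reflux
Reagents that add atoms: none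
Why: Williamson O-allylation of the phenol under mild carbonate conditions.

Step 13
Reactants: 24 methyl 3-methoxy-4-(prop-2-en-1-yloxy)benzoate
Product: 25 methyl 4-hydroxy-3-methoxy-5-(prop-2-en-1-yl)benzoate
Conditions: N,N-diethylaniline, 200 °C
Reagents that add atoms: none
Why: Aromatic Claisen rearrangement, a [3,3]-sigmatropic shift to the only free ortho position followed by tautomerisation, places the three-carbon chain next to the phenol where ring C needs its branch.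

Step 14
Reactants: 25 methyl 4-hydroxy-3-methoxy-5-(prop-2-en-1-yl)benzoate
Product: 26 methyl 4-(TBS-oxy)-3-methoxy-5-(prop-2-en-1-yl)benzoate
Conditions: TBSCl, imidazole, DMF, rt to 40 °C
Reagents that add atoms: tert-butyldimethylsilyl chloride, CC(C)(C)[Si](C)(C)Cl
Why: Silylation of the hindered phenol keeps it from lactonising onto the arylacetic acid made next.

Step 15
Reactants: 26 methyl 4-(TBS-oxy)-3-methoxy-5-(prop-2-en-1-yl)benzoate
Product: 28 2-[2-(TBS-oxy)-3-methoxy-5-(methoxycarbonyl)phenyl]acetic acid, via arylacetaldehyde 27 (not isolated)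
Conditions: O3, MeCN/H2O, 0 °C; then NaClO2 (aq), 0 °C to rt
Reagents that add atoms: ozone, [O-][O+]=O; sodium chlorite, [Na+].[O-]Cl=O
Why: Ozonolysis in aqueous acetonitrile, where water traps the carbonyl oxide, gives the arylacetaldehyde directly and chlorite oxidation (Pinnick-type, the hydrogen peroxide formed serving as hypochlorite scavenger) takes it to the acid before it can enolise or condense, while the ester-deactivated arene is attacked far more slowly than the alkene.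

Step 16
Reactants: 28 2-[2-(TBS-oxy)-3-methoxy-5-(methoxycarbonyl)phenyl]acetic acid; 3 (4S)-4-benzyl-1,3-oxazolidin-2-one
Product: 30 methyl 3-{2-[(4S)-4-benzyl-2-oxo-1,3-oxazolidin-3-yl]-2-oxoethyl}-4-(TBS-oxy)-5-methoxybenzoate, via mixed pivalic anhydride 29 (not isolated)
Conditions: t-BuCOCl, Et3N, THF, −20 °C; then 3, LiCl, −20 °C to rt
Reagents that add atoms: pivaloyl chloride, CC(C)(C)C(=O)Cl (its acyl group is carried only by 29)
Why: Mixed-anhydride N-acylation of the oxazolidinone, activated by LiCl and Et3N, attaches the auxiliary without strong base.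

Step 17
Reactants: 30 methyl 3-{2-[(4S)-4-benzyl-2-oxo-1,3-oxazolidin-3-yl]-2-oxoethyl}-4-(TBS-oxy)-5-methoxybenzoate; 2 4-(TBS-oxy)-3-methoxybenzaldehyde
Product: 32 methyl 3-{(2R,3S)-3-Ar-1-[(4S)-4-benzyl-2-oxo-1,3-oxazolidin-3-yl]-3-hydroxy-1-oxopropan-2-yl}-4-(TBS-oxy)-5-methoxybenzoate, via trimethylsilyl ether 31 (not isolated)
Conditions: MgCl2 (0.2 equiv), Et3N, Me3SiCl, EtOAc, rt; then AcOH/THF/H2O, rt
Reagents that add atoms: chlorotrimethylsilane, C[Si](C)(C)Cl (its silyl group is carried only by 31)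
Why: Magnesium halide-catalysed direct anti aldol of an N-acyl oxazolidinone with an aromatic aldehyde, in which soft enolisation by MgCl2/Et3N gives the chelated Z enolate that is attacked on the face opposite the benzyl group through a boat-like transition state to set the 2R,3S anti pair, silylation of the magnesium aldolate by Me3SiCl driving turnover and preventing retro-aldol and mild acid then freeing the alcohol.

Step 18
Reactants: 32 methyl 3-{(2R,3S)-3-Ar-1-[(4S)-4-benzyl-2-oxo-1,3-oxazolidin-3-yl]-3-hydroxy-1-oxopropan-2-yl}-4-(TBS-oxy)-5-methoxybenzoate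
Product: 33 methyl 3-[(1S,2S)-1-Ar-1,3-dihydroxypropan-2-yl]-4-(TBS-oxy)-5-methoxybenzoate
Conditions: NaBH4, THF/H2O, 0 °C to rt
Reagents that add atoms: none
Why: Borohydride reductive cleavage of the imide gives the 1,3-diol and returns 3 without reducing the electron-rich aryl methyl ester, and the two centres are no longer epimerisable once the carbonyl is gone.

Step 19
Reactants: 33 methyl 3-[(1S,2S)-1-Ar-1,3-dihydroxypropan-2-yl]-4-(TBS-oxy)-5-methoxybenzoate
Product: 34 methyl 3-[(1S,2S)-1-Ar-1,3-bis(TBS-oxy)propan-2-yl]-4-(TBS-oxy)-5-methoxybenzoate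
Conditions: t-BuMe2SiOTf, 2,6-lutidine, CH2Cl2, −78 to 0 °C
Reagents that add atoms: tert-butyldimethylsilyl triflate, CC(C)(C)[Si](C)(C)OS(=O)(=O)C(F)(F)F
Why: Silylation with the reactive silyl triflate and a hindered base protects both the primary and the hindered benzylic secondary alcohol without ionising the electron-rich benzylic position.

Step 20
Reactants: 34 methyl 3-[(1S,2S)-1-Ar-1,3-bis(TBS-oxy)propan-2-yl]-4-(TBS-oxy)-5-methoxybenzoate
Product: 35 {3-[(1S,2S)-1-Ar-1,3-bis(TBS-oxy)propan-2-yl]-4-(TBS-oxy)-5-methoxyphenyl}methanol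
Conditions: i-Bu2AlH, CH2Cl2, −78 °C
Reagents that add atoms: none
Why: Hydride reduction of the aryl ester to the benzylic alcohol at low temperature, to which the silyl ethers are inert.

Step 21
Reactants: 35 {3-[(1S,2S)-1-Ar-1,3-bis(TBS-oxy)propan-2-yl]-4-(TBS-oxy)-5-methoxyphenyl}methanol
Product: 36 1-(bromomethyl)-3-[(1S,2S)-1-Ar-1,3-bis(TBS-oxy)propan-2-yl]-4-(TBS-oxy)-5-methoxybenzene
Conditions: CBr4, PPh3, CH2Cl2, 0 °C
Reagents that add atoms: carbon tetrabromide, BrC(Br)(Br)Br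
Why: Appel bromination of the primary benzylic alcohol under neutral conditions, the bromide being used at once because of its p-silyloxy activation.

**Assembly and endgame**

Step 22
Reactants: 21 (4R)-4-(prop-2-yn-1-yl)oxolan-2-one; 36 1-(bromomethyl)-3-[(1S,2S)-1-Ar-1,3-bis(TBS-oxy)propan-2-yl]-4-(TBS-oxy)-5-methoxybenzene
Product: 37 (3R,4R)-3-({3-[(1S,2S)-1-Ar-1,3-bis(TBS-oxy)propan-2-yl]-4-(TBS-oxy)-5-methoxyphenyl}methyl)-4-(prop-2-yn-1-yl)oxolan-2-one
Conditions: LiN(i-Pr)2 (2.1 equiv), THF, −78 °C; then 36, −78 to −40 °C; aq NH4Cl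
Reagents that add atoms: none
Why: Stereoselective enolate alkylation of a β-substituted γ-butyrolactone, in which two equivalents of amide base give the enolate together with the lithium acetylide and only the enolate carbon is alkylated by the benzylic bromide at low temperature, anti to the β-propargyl group, so that the α-centre is set as R (trans) under substrate control.

Step 23
Reactants: 15 pentacarbonyl{methoxy[(2S,3R)-2-Ar-3-(TBS-oxymethyl)-2,3-dihydrofuran-5-yl]methylidene}chromium; 37 (3R,4R)-3-({3-[(1S,2S)-1-Ar-1,3-bis(TBS-oxy)propan-2-yl]-4-(TBS-oxy)-5-methoxyphenyl}methyl)-4-(prop-2-yn-1-yl)oxolan-2-one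
Product: 39 (3R,4R)-3-({3-[(1S,2S)-1-Ar-1,3-bis(TBS-oxy)propan-2-yl]-4-(TBS-oxy)-5-methoxyphenyl}methyl)-4-{[(2S,3R)-2-Ar-3-(TBS-oxymethyl)-4-hydroxy-7-methoxy-2,3-dihydro-1-benzofuran-5-yl]methyl}oxolan-2-one, via arene tricarbonylchromium complex 38 (not isolated)
Conditions: THF (degassed, 0.05 M), 50 °C; then air, Et2O, daylight, rt
Reagents that add atoms: none
Why: Thermal loss of one cis CO from 15 lets the alkyne of 37 coordinate and insert into the Cr=C bond with its CH terminus bonded to the carbene carbon, CO then inserts to give an η4-vinylketene, which ring-closes onto C4 of the dihydrofuran, and tautomerisation of the cyclohexadienone gives the phenol bound to Cr(CO)3 (38) that air releases as 39. The closest known reaction is the Dötz benzannulation of methoxycarbene complexes carrying a cyclic enol ether (α-alkoxyalkenyl) group with terminal alkynes. Ring B closes by a 6π-electrocyclisation of the dienylketene (C4–C3a bond) after the C7–C6 and C5–C4 bonds have formed on the metal. No stereocentre is created, and the six existing ones lie outside the reacting π-system and are not acidic under the neutral conditions. The step needs the alkyne to insert with its substituted carbon away from the carbene carbon, which the steric preference of terminal alkynes in this reaction provides, so that the lactone CH2 ends on C5 next to the new C4 hydroxyl and the hydrogen on C6 next to the methoxy-bearing C7. It also needs CO insertion to win over cyclopentannulation, which alkenyl complexes in THF favour, and a non-oxidising release from chromium (air, not a strong oxidant) so that the p-methoxyphenol is not taken on to a quinone.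

Step 24
Reactants: 39 the C4 phenol from step 23
Product: 40 (2S,3R)-2-Ar-3-(TBS-oxymethyl)-7-methoxy-5-{[(3R,4R)-4-({3-[(1S,2S)-1-Ar-1,3-bis(TBS-oxy)propan-2-yl]-4-(TBS-oxy)-5-methoxyphenyl}methyl)-5-oxooxolan-3-yl]methyl}-2,3-dihydro-1-benzofuran-4-yl trifluoromethanesulfonate
Conditions: Tf2O, pyridine, CH2Cl2, 0 °C
Reagents that add atoms: trifluoromethanesulfonic anhydride, O=S(=O)(OS(=O)(=O)C(F)(F)F)C(F)(F)F
Why: Sulfonylation of the only free hydroxyl, the hindered C4 phenol, with Tf2O and pyridine (aryl triflate formation), conditions too weakly basic to enolise the lactone.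

Step 25
Reactants: 40 the C4 aryl triflate from step 24
Product: 41 (3R,4R)-3-({3-[(1S,2S)-1-Ar-1,3-bis(TBS-oxy)propan-2-yl]-4-(TBS-oxy)-5-methoxyphenyl}methyl)-4-{[(2S,3R)-2-Ar-3-(TBS-oxymethyl)-7-methoxy-2,3-dihydro-1-benzofuran-5-yl]methyl}oxolan-2-one
Conditions: Pd(OAc)2, Fe(C5H4PPh2)2 (1,1'-bis(diphenylphosphino)ferrocene), HCO2H, Et3N, DMF, 70 °C
Reagents that add atoms: none
Why: Palladium-catalysed transfer hydrogenolysis of the aryl triflate, in which oxidative addition to zerovalent palladium, exchange of triflate for formate, loss of CO2 and C–H reductive elimination replace the oxygen by hydrogen without affecting the silyl ethers or the lactone.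

Step 26
Reactants: 41 the hexakis-TBS ether of the target
Product: 42 CNP0186558.2, (3R,4R)-3-({4-hydroxy-3-[(1S,2S)-1,3-dihydroxy-1-(4-hydroxy-3-methoxyphenyl)propan-2-yl]-5-methoxyphenyl}methyl)-4-{[(2S,3R)-2-(4-hydroxy-3-methoxyphenyl)-3-(hydroxymethyl)-7-methoxy-2,3-dihydro-1-benzofuran-5-yl]methyl}oxolan-2-one
Conditions: Bu4NF, AcOH, THF, 0 °C to rt
Reagents that add atoms: none
Why: Fluoride-induced cleavage of all six silyl ethers (global desilylation), buffered with acetic acid so that the phenoxides are protonated at once and neither the lactone nor the p-hydroxybenzylic alcohol is exposed to base.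

**Compound list**

1 | vanillin (4-hydroxy-3-methoxybenzaldehyde) | COc1cc(C=O)ccc1O | starting material
2 | 4-(TBS-oxy)-3-methoxybenzaldehyde | COc1cc(C=O)ccc1O[Si](C)(C)C(C)(C)C | intermediate
3 | (4S)-4-benzyl-1,3-oxazolidin-2-one | O=C1N[C@@H](Cc2ccccc2)CO1 | starting material
4 | methyl 4-chloro-4-oxobutanoate | COC(=O)CCC(=O)Cl | starting material
5 | methyl 4-[(4S)-4-benzyl-2-oxo-1,3-oxazolidin-3-yl]-4-oxobutanoate | COC(=O)CCC(=O)N1[C@@H](Cc2ccccc2)COC1=O | intermediate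
6 | methyl (3S,4S)-4-Ar-3-[(4S)-4-benzyl-2-oxo-1,3-oxazolidine-3-carbonyl]-4-hydroxybutanoate (syn aldol adduct) | COC(=O)C[C@H](C(=O)N1[C@@H](Cc2ccccc2)COC1=O)[C@H](O)c1ccc(O[Si](C)(C)C(C)(C)C)c(OC)c1 | intermediate
7 | (4S)-4-benzyl-3-[(2S,3S)-2-Ar-5-oxooxolane-3-carbonyl]-1,3-oxazolidin-2-one (trans lactone) | O=C1C[C@H](C(=O)N2[C@@H](Cc3ccccc3)COC2=O)[C@@H](c2ccc(O[Si](C)(C)C(C)(C)C)c(OC)c2)O1 | intermediate
8 | (4R,5S)-5-Ar-4-(hydroxymethyl)oxolan-2-one | O=C1C[C@H](CO)[C@@H](c2ccc(O[Si](C)(C)C(C)(C)C)c(OC)c2)O1 | intermediate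
9 | (4R,5S)-5-Ar-4-(TBS-oxymethyl)oxolan-2-one | O=C1C[C@H](CO[Si](C)(C)C(C)(C)C)[C@@H](c2ccc(O[Si](C)(C)C(C)(C)C)c(OC)c2)O1 | intermediate
10 | (2S,3R)-2-Ar-3-(TBS-oxymethyl)-2,3-dihydrofuran-5-yl trifluoromethanesulfonate | O=S(=O)(OC1=C[C@H](CO[Si](C)(C)C(C)(C)C)[C@@H](c2ccc(O[Si](C)(C)C(C)(C)C)c(OC)c2)O1)C(F)(F)F | intermediate
11 | [(2S,3R)-2-Ar-3-(TBS-oxymethyl)-2,3-dihydrofuran-5-yl]trimethylstannane | C[Sn](C)(C)C1=C[C@H](CO[Si](C)(C)C(C)(C)C)[C@@H](c2ccc(O[Si](C)(C)C(C)(C)C)c(OC)c2)O1 | intermediate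
12 | hexacarbonylchromium, Cr(CO)6 | O=C=[Cr](=C=O)(=C=O)(=C=O)(=C=O)=C=O | starting material
13 | (2S,3R)-2-Ar-3-(TBS-oxymethyl)-5-lithio-2,3-dihydrofuran | [Li]C1=C[C@H](CO[Si](C)(C)C(C)(C)C)[C@@H](c2ccc(O[Si](C)(C)C(C)(C)C)c(OC)c2)O1 | intermediate
14 | lithium pentacarbonyl{[(2S,3R)-2-Ar-3-(TBS-oxymethyl)-2,3-dihydrofuran-5-yl]carbonyl}chromate | [Li+].[O-]C(=[Cr](=C=O)(=C=O)(=C=O)(=C=O)=C=O)C1=C[C@H](CO[Si](C)(C)C(C)(C)C)[C@@H](c2ccc(O[Si](C)(C)C(C)(C)C)c(OC)c2)O1 | intermediate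
15 | pentacarbonyl{methoxy[(2S,3R)-2-Ar-3-(TBS-oxymethyl)-2,3-dihydrofuran-5-yl]methylidene}chromium | COC(=[Cr](=C=O)(=C=O)(=C=O)(=C=O)=C=O)C1=C[C@H](CO[Si](C)(C)C(C)(C)C)[C@@H](c2ccc(O[Si](C)(C)C(C)(C)C)c(OC)c2)O1 | intermediate
16 | pent-4-ynoyl chloride | C#CCCC(=O)Cl | starting material
17 | (4S)-4-benzyl-3-(pent-4-ynoyl)-1,3-oxazolidin-2-one | C#CCCC(=O)N1[C@@H](Cc2ccccc2)COC1=O | intermediate
18 | tert-butyl bromoacetate | CC(C)(C)OC(=O)CBr | starting material
19 | tert-butyl (3R)-3-[(4S)-4-benzyl-2-oxo-1,3-oxazolidine-3-carbonyl]hex-5-ynoate | C#CC[C@H](CC(=O)OC(C)(C)C)C(=O)N1[C@@H](Cc2ccccc2)COC1=O | intermediate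
20 | tert-butyl (3R)-3-(hydroxymethyl)hex-5-ynoate | C#CC[C@H](CC(=O)OC(C)(C)C)CO | intermediate
21 | (4R)-4-(prop-2-yn-1-yl)oxolan-2-one | C#CC[C@H]1COC(=O)C1 | intermediate
22 | methyl vanillate (methyl 4-hydroxy-3-methoxybenzoate) | COC(=O)c1ccc(O)c(OC)c1 | starting material
23 | allyl bromide | C=CCBr | starting material
24 | methyl 3-methoxy-4-(prop-2-en-1-yloxy)benzoate | COC(=O)c1ccc(OCC=C)c(OC)c1 | intermediate
25 | methyl 4-hydroxy-3-methoxy-5-(prop-2-en-1-yl)benzoate | COC(=O)c1cc(CC=C)c(O)c(OC)c1 | intermediate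
26 | methyl 4-(TBS-oxy)-3-methoxy-5-(prop-2-en-1-yl)benzoate | COC(=O)c1cc(CC=C)c(O[Si](C)(C)C(C)(C)C)c(OC)c1 | intermediate
27 | methyl 4-(TBS-oxy)-3-methoxy-5-(2-oxoethyl)benzoate | COC(=O)c1cc(CC=O)c(O[Si](C)(C)C(C)(C)C)c(OC)c1 | intermediate
28 | 2-[2-(TBS-oxy)-3-methoxy-5-(methoxycarbonyl)phenyl]acetic acid | COC(=O)c1cc(CC(=O)O)c(O[Si](C)(C)C(C)(C)C)c(OC)c1 | intermediate
29 | mixed anhydride of 28 with pivalic acid | COC(=O)c1cc(CC(=O)OC(=O)C(C)(C)C)c(O[Si](C)(C)C(C)(C)C)c(OC)c1 | intermediate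
30 | methyl 3-{2-[(4S)-4-benzyl-2-oxo-1,3-oxazolidin-3-yl]-2-oxoethyl}-4-(TBS-oxy)-5-methoxybenzoate | COC(=O)c1cc(CC(=O)N2[C@@H](Cc3ccccc3)COC2=O)c(O[Si](C)(C)C(C)(C)C)c(OC)c1 | intermediate
31 | trimethylsilyl ether of 32 at the secondary hydroxyl | COC(=O)c1cc([C@@H](C(=O)N2[C@@H](Cc3ccccc3)COC2=O)[C@H](O[Si](C)(C)C)c2ccc(O[Si](C)(C)C(C)(C)C)c(OC)c2)c(O[Si](C)(C)C(C)(C)C)c(OC)c1 | intermediate
32 | methyl 3-{(2R,3S)-3-Ar-1-[(4S)-4-benzyl-2-oxo-1,3-oxazolidin-3-yl]-3-hydroxy-1-oxopropan-2-yl}-4-(TBS-oxy)-5-methoxybenzoate (anti aldol adduct) | COC(=O)c1cc([C@@H](C(=O)N2[C@@H](Cc3ccccc3)COC2=O)[C@H](O)c2ccc(O[Si](C)(C)C(C)(C)C)c(OC)c2)c(O[Si](C)(C)C(C)(C)C)c(OC)c1 | intermediate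
33 | methyl 3-[(1S,2S)-1-Ar-1,3-dihydroxypropan-2-yl]-4-(TBS-oxy)-5-methoxybenzoate | COC(=O)c1cc([C@@H](CO)[C@H](O)c2ccc(O[Si](C)(C)C(C)(C)C)c(OC)c2)c(O[Si](C)(C)C(C)(C)C)c(OC)c1 | intermediate
34 | methyl 3-[(1S,2S)-1-Ar-1,3-bis(TBS-oxy)propan-2-yl]-4-(TBS-oxy)-5-methoxybenzoate | COC(=O)c1cc([C@@H](CO[Si](C)(C)C(C)(C)C)[C@H](O[Si](C)(C)C(C)(C)C)c2ccc(O[Si](C)(C)C(C)(C)C)c(OC)c2)c(O[Si](C)(C)C(C)(C)C)c(OC)c1 | intermediate
35 | {3-[(1S,2S)-1-Ar-1,3-bis(TBS-oxy)propan-2-yl]-4-(TBS-oxy)-5-methoxyphenyl}methanol | OCc1cc([C@@H](CO[Si](C)(C)C(C)(C)C)[C@H](O[Si](C)(C)C(C)(C)C)c2ccc(O[Si](C)(C)C(C)(C)C)c(OC)c2)c(O[Si](C)(C)C(C)(C)C)c(OC)c1 | intermediate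
36 | 1-(bromomethyl)-3-[(1S,2S)-1-Ar-1,3-bis(TBS-oxy)propan-2-yl]-4-(TBS-oxy)-5-methoxybenzene | BrCc1cc([C@@H](CO[Si](C)(C)C(C)(C)C)[C@H](O[Si](C)(C)C(C)(C)C)c2ccc(O[Si](C)(C)C(C)(C)C)c(OC)c2)c(O[Si](C)(C)C(C)(C)C)c(OC)c1 | intermediate
37 | (3R,4R)-3-({3-[(1S,2S)-1-Ar-1,3-bis(TBS-oxy)propan-2-yl]-4-(TBS-oxy)-5-methoxyphenyl}methyl)-4-(prop-2-yn-1-yl)oxolan-2-one | COc1cc([C@@H](O[Si](C)(C)C(C)(C)C)[C@H](CO[Si](C)(C)C(C)(C)C)c2cc(C[C@H]3C(=O)OC[C@@H]3CC#C)cc(OC)c2O[Si](C)(C)C(C)(C)C)ccc1O[Si](C)(C)C(C)(C)C | intermediate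
38 | tricarbonylchromium complex of 39 (Cr(CO)3 bound η6 to ring B; written as two dot-joined parts) | COc1cc([C@@H](O[Si](C)(C)C(C)(C)C)[C@H](CO[Si](C)(C)C(C)(C)C)c2cc(C[C@H]3C(=O)OC[C@@H]3Cc3cc(OC)c4c(c3O)[C@H](CO[Si](C)(C)C(C)(C)C)[C@@H](c3ccc(O[Si](C)(C)C(C)(C)C)c(OC)c3)O4)cc(OC)c2O[Si](C)(C)C(C)(C)C)ccc1O[Si](C)(C)C(C)(C)C.O=C=[Cr](=C=O)=C=O | intermediate
39 | (3R,4R)-3-({3-[(1S,2S)-1-Ar-1,3-bis(TBS-oxy)propan-2-yl]-4-(TBS-oxy)-5-methoxyphenyl}methyl)-4-{[(2S,3R)-2-Ar-3-(TBS-oxymethyl)-4-hydroxy-7-methoxy-2,3-dihydro-1-benzofuran-5-yl]methyl}oxolan-2-one | COc1cc([C@@H](O[Si](C)(C)C(C)(C)C)[C@H](CO[Si](C)(C)C(C)(C)C)c2cc(C[C@H]3C(=O)OC[C@@H]3Cc3cc(OC)c4c(c3O)[C@H](CO[Si](C)(C)C(C)(C)C)[C@@H](c3ccc(O[Si](C)(C)C(C)(C)C)c(OC)c3)O4)cc(OC)c2O[Si](C)(C)C(C)(C)C)ccc1O[Si](C)(C)C(C)(C)C | intermediate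
40 | C4 trifluoromethanesulfonate of 39 (ring B aryl triflate) | COc1cc([C@@H](O[Si](C)(C)C(C)(C)C)[C@H](CO[Si](C)(C)C(C)(C)C)c2cc(C[C@H]3C(=O)OC[C@@H]3Cc3cc(OC)c4c(c3OS(=O)(=O)C(F)(F)F)[C@H](CO[Si](C)(C)C(C)(C)C)[C@@H](c3ccc(O[Si](C)(C)C(C)(C)C)c(OC)c3)O4)cc(OC)c2O[Si](C)(C)C(C)(C)C)ccc1O[Si](C)(C)C(C)(C)C | intermediate
41 | hexakis-TBS ether of the target (ring B C4 now bears hydrogen) | COc1cc([C@@H](O[Si](C)(C)C(C)(C)C)[C@H](CO[Si](C)(C)C(C)(C)C)c2cc(C[C@H]3C(=O)OC[C@@H]3Cc3cc(OC)c4c(c3)[C@H](CO[Si](C)(C)C(C)(C)C)[C@@H](c3ccc(O[Si](C)(C)C(C)(C)C)c(OC)c3)O4)cc(OC)c2O[Si](C)(C)C(C)(C)C)ccc1O[Si](C)(C)C(C)(C)C | intermediate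
42 | CNP0186558.2, (3R,4R)-3-({4-hydroxy-3-[(1S,2S)-1,3-dihydroxy-1-(4-hydroxy-3-methoxyphenyl)propan-2-yl]-5-methoxyphenyl}methyl)-4-{[(2S,3R)-2-(4-hydroxy-3-methoxyphenyl)-3-(hydroxymethyl)-7-methoxy-2,3-dihydro-1-benzofuran-5-yl]methyl}oxolan-2-one | COc1cc([C@@H](O)[C@H](CO)c2cc(C[C@H]3C(=O)OC[C@@H]3Cc3cc(OC)c4c(c3)[C@H](CO)[C@@H](c3ccc(O)c(OC)c3)O4)cc(OC)c2O)ccc1O | target

**Step count and risks**

Total: 26 steps. Longest linear sequence: 15 steps (22 → 24 → 25 → 26 → 28 → 30 → 32 → 33 → 34 → 35 → 36 → 37 → 39 → 40 → 41 → 42, steps 12 to 26).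

Steps most likely to fail:

Step 23. Alkyne uptake by the hindered, heavily silylated 37 may be slower than thermal decay of 15, and cyclopentannulation without CO insertion or incorporation of two alkynes may compete, so that material from the longest branch is lost. Fallback, which closes ring B by the same benzannulation but before the lactone is benzylated: 15 is heated with the small alkyne 21, which can be used in excess (THF, 50 °C; then air), to give (4R)-4-{[(2S,3R)-2-Ar-3-(TBS-oxymethyl)-4-hydroxy-7-methoxy-2,3-dihydro-1-benzofuran-5-yl]methyl}oxolan-2-one F1. Tf2O and pyridine convert it into (2S,3R)-2-Ar-3-(TBS-oxymethyl)-7-methoxy-5-{[(3R)-5-oxooxolan-3-yl]methyl}-2,3-dihydro-1-benzofuran-4-yl trifluoromethanesulfonate F2, and Pd(OAc)2, Fe(C5H4PPh2)2, HCO2H and Et3N in DMF reduce this to (4R)-4-{[(2S,3R)-2-Ar-3-(TBS-oxymethyl)-7-methoxy-2,3-dihydro-1-benzofuran-5-yl]methyl}oxolan-2-one F3. Its lithium enolate (LiN(i-Pr)2, THF, −78 °C) is alkylated with bromide 36 trans to the C4 substituent, which returns to the route at 41.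

Step 17. The α-aryl imide may show poor facial or syn/anti selection under magnesium catalysis, and the acidic α-CH of the adduct may epimerise in the presence of Et3N. Fallback, an anti-selective allylboration in place of the aldol, setting out from 26: isomerisation of the allyl group (RuHCl(CO)(PPh3)3, toluene, 80 °C) gives methyl 4-(TBS-oxy)-3-methoxy-5-[(1E)-prop-1-en-1-yl]benzoate F4. Cross-metathesis with allylboronic acid pinacol ester (second-generation Grubbs catalyst RuCl2(=CHPh)(PCy3)(H2IMes), CH2Cl2, 40 °C) gives methyl 4-(TBS-oxy)-3-methoxy-5-[(1E)-3-(4,4,5,5-tetramethyl-1,3,2-dioxaborolan-2-yl)prop-1-en-1-yl]benzoate F5. Addition of F5 to aldehyde 2 is catalysed by 3,3'-bis(2,4,6-triisopropylphenyl)-1,1'-binaphthyl-2,2'-diyl hydrogen phosphate, using the enantiomer that directs the boronate to the Si face of 2 (the S acid if the sense known for benzaldehyde holds). The chair transition state of the E boronate should give the anti homoallylic alcohol methyl 3-[(1S,2R)-1-Ar-1-hydroxybut-3-en-2-yl]-4-(TBS-oxy)-5-methoxybenzoate F6. Ozonolysis of the vinyl group with NaBH4 work-up (O3, CH2Cl2/MeOH, −78 °C; NaBH4) turns it into the CH2OH group and returns to the route at 33.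

Step 6. The five-membered ketene acetal triflate may hydrolyse back to 9 or decompose before oxidative addition, so that little stannane is obtained. Fallback, an anomeric sulfone route to the same stannane, setting out from 9: i-Bu2AlH (CH2Cl2, −78 °C) gives the lactol (4R,5S)-5-Ar-4-(TBS-oxymethyl)oxolan-2-ol F7 as an anomer mixture. PhSO2H and CaCl2 in CH2Cl2 give (2S,3R)-2-Ar-3-(TBS-oxymethyl)-5-(phenylsulfonyl)oxolane F8. Deprotonation next to sulfur (n-BuLi, THF, −78 °C) and quenching with Me3SnCl give (2S,3R)-2-Ar-3-(TBS-oxymethyl)-5-(phenylsulfonyl)-5-(trimethylstannyl)oxolane F9, which should lose benzenesulfinic acid on warming with i-Pr2NEt in CHCl3 and so returns to the route at 11.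

**Further compounds**

F1 | step 23 | (4R)-4-{[(2S,3R)-2-Ar-3-(TBS-oxymethyl)-4-hydroxy-7-methoxy-2,3-dihydro-1-benzofuran-5-yl]methyl}oxolan-2-one | O=C1C[C@@H](Cc2cc(OC)c3c(c2O)[C@H](CO[Si](C)(C)C(C)(C)C)[C@@H](c2ccc(O[Si](C)(C)C(C)(C)C)c(OC)c2)O3)CO1
F2 | step 23 | (2S,3R)-2-Ar-3-(TBS-oxymethyl)-7-methoxy-5-{[(3R)-5-oxooxolan-3-yl]methyl}-2,3-dihydro-1-benzofuran-4-yl trifluoromethanesulfonate | O=C1C[C@@H](Cc2cc(OC)c3c(c2OS(=O)(=O)C(F)(F)F)[C@H](CO[Si](C)(C)C(C)(C)C)[C@@H](c2ccc(O[Si](C)(C)C(C)(C)C)c(OC)c2)O3)CO1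
F3 | step 23 | (4R)-4-{[(2S,3R)-2-Ar-3-(TBS-oxymethyl)-7-methoxy-2,3-dihydro-1-benzofuran-5-yl]methyl}oxolan-2-one | O=C1C[C@@H](Cc2cc(OC)c3c(c2)[C@H](CO[Si](C)(C)C(C)(C)C)[C@@H](c2ccc(O[Si](C)(C)C(C)(C)C)c(OC)c2)O3)CO1
F4 | step 17 | methyl 4-(TBS-oxy)-3-methoxy-5-[(1E)-prop-1-en-1-yl]benzoate | COC(=O)c1cc(/C=C/C)c(O[Si](C)(C)C(C)(C)C)c(OC)c1
F5 | step 17 | methyl 4-(TBS-oxy)-3-methoxy-5-[(1E)-3-(4,4,5,5-tetramethyl-1,3,2-dioxaborolan-2-yl)prop-1-en-1-yl]benzoate | COC(=O)c1cc(/C=C/CB2OC(C)(C)C(C)(C)O2)c(O[Si](C)(C)C(C)(C)C)c(OC)c1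
F6 | step 17 | methyl 3-[(1S,2R)-1-Ar-1-hydroxybut-3-en-2-yl]-4-(TBS-oxy)-5-methoxybenzoate | COC(=O)c1cc([C@@H](C=C)[C@H](O)c2ccc(O[Si](C)(C)C(C)(C)C)c(OC)c2)c(O[Si](C)(C)C(C)(C)C)c(OC)c1
F7 | step 6 | (4R,5S)-5-Ar-4-(TBS-oxymethyl)oxolan-2-ol (anomer mixture) | OC1C[C@H](CO[Si](C)(C)C(C)(C)C)[C@@H](c2ccc(O[Si](C)(C)C(C)(C)C)c(OC)c2)O1
F8 | step 6 | (2S,3R)-2-Ar-3-(TBS-oxymethyl)-5-(phenylsulfonyl)oxolane (mixture at C5) | O=S(=O)(c1ccccc1)C1C[C@H](CO[Si](C)(C)C(C)(C)C)[C@@H](c2ccc(O[Si](C)(C)C(C)(C)C)c(OC)c2)O1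
F9 | step 6 | (2S,3R)-2-Ar-3-(TBS-oxymethyl)-5-(phenylsulfonyl)-5-(trimethylstannyl)oxolane | C[Sn](C)(C)C1(S(=O)(=O)c2ccccc2)C[C@H](CO[Si](C)(C)C(C)(C)C)[C@@H](c2ccc(O[Si](C)(C)C(C)(C)C)c(OC)c2)O1
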